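**Plan**

- Retrosynthetic cuts: the C5'–OH back to an enone (ketone reduction); C2'–C3' to a terminal alkyne plus 2-methylpenta-1,4-dien-3-ol (Alder-ene); C4–Br/C3–Cl to the C3=C4 alkene; last the ring bond C1–C2, with the C4–O bond restored, to an oxolane.
- Forward: (R)-linalool is cut at its trisubstituted alkene to a lactol and alkynylated. The carbocycle then arises in one event, a [2,3]-Wittig ring expansion of the 2-alkynyl-5-methyl-5-vinyloxolane to (S)-1-ethynyl-4-methylcyclohex-3-en-1-ol. Halogens follow, then the side chain.
- Enabling feature: in the oxolane the propargylic C2–H and the allylic ether bond O1–C5 (C5 carries the vinyl group) sit 1,3 across the five-membered ring, so a C2 anion can reach the vinyl terminus on one ring face only while O1–C5 breaks.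
- Stereochemistry: C1 by 1,4-chirality transfer from the linalool stereocentre (5R to 1S); C3/C4 relayed from the C1 hydroxyl (directed epoxidation, trans-diaxial chloride opening, bromide entry with 1,2-chlorine shift); C5' by CBS reduction.

Key step: step 4

Remark: ring carbons are numbered C1 (carbinol) to C6 with Cl on C3 and Br on C4, side-chain carbons C1' to C7' from the exocyclic methylene; purchased (R)-(−)-linalool of high enantiomeric purity is assumed.

**Route**

Step 1
Reactants: 1 (R)-(−)-linalool
Product: 4 (5R)-5-ethenyl-5-methyloxolan-2-ol (anomer mixture), via secondary ozonide 2 (not isolated), via hydroxy aldehyde 3 (not isolated)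
Conditions: O3 (1 equiv; Sudan Red 7B as end-point indicator), CH2Cl2, −78 °C; then Me2S, −78 °C to rt
Reagents that add atoms: ozone, [O-][O+]=O
Why: Chemoselective ozonolysis (Criegee mechanism) should cleave the electron-rich trisubstituted alkene well before the vinyl group, which is deactivated by the allylic hydroxyl, and the γ-hydroxy aldehyde closes spontaneously to the lactol; the quaternary stereocentre is untouched.

Step 2
Reactants: 4 (5R)-5-ethenyl-5-methyloxolan-2-ol
Product: 5 (5R)-5-ethenyl-5-methyloxolan-2-yl acetate (anomer mixture)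
Conditions: Ac2O, Et3N, 4-(dimethylamino)pyridine (cat.), CH2Cl2, 0 °C to rt
Reagents that add atoms: acetic anhydride, CC(=O)OC(C)=O
Why: Standard nucleophile-catalysed acylation turns the lactol hydroxyl into a leaving group; the anomeric configuration is irrelevant because this carbon is planarised in steps 3 and 4.

Step 3
Reactants: 5 (5R)-5-ethenyl-5-methyloxolan-2-yl acetate; 6 tributyl[(trimethylsilyl)ethynyl]stannane
Product: 8 (5R)-5-ethenyl-5-methyl-2-[(trimethylsilyl)ethynyl]oxolane (both C2 epimers), via oxocarbenium ion 7 (not isolated)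
Conditions: BF3·OEt2, CH2Cl2, −78 °C
Reagents that add atoms: tributyl[(trimethylsilyl)ethynyl]stannane 6, CCCC[Sn](CCCC)(CCCC)C#C[Si](C)(C)C
Why: Lewis-acid ionisation of the anomeric acetate and capture of the oxocarbenium ion by the alkynylstannane (C-glycosylation-type alkynylation of a cyclic O-acetal) should outrun ionisation of the tertiary allylic ether at −78 °C; both C2 epimers are usable because C2 is deprotonated next.

Step 4
Reactants: 8 (5R)-5-ethenyl-5-methyl-2-[(trimethylsilyl)ethynyl]oxolane
Product: 11 (1S)-1-ethynyl-4-methylcyclohex-3-en-1-ol, via lithiated ether 9 (not isolated), via silylalkynyl carbinol 10 (not isolated)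
Conditions: n-BuLi, THF, −78 to −20 °C; then MeOH, K2CO3, rt
Reagents that add atoms: none
Why: Proposed new method: n-BuLi removes the propargylic, oxygen-bound C2–H of the oxolane (the only acidified C–H; both C2 epimers give the same planar silylpropargyl/allenyl anion), and this carbon attacks the terminal carbon of the C5 vinyl group while the allylic O1–C5 bond breaks, a [2,3]-Wittig shift whose closest known relatives are the [2,3]-Wittig rearrangement of allyl propargyl ethers and the Wittig ring contractions of cyclic allylic ethers. Because the two termini sit 1,3 across one ring, the shift turns the oxolane into the cyclohexene; the ring is closed through the usual five-centre envelope transition state embedded in a 7-oxanorbornene-like array (a sigmatropic ring expansion, not a simple exo or endo closure), driven by the change from carbanion to alkoxide and by loss of the ether ring. The new C1 stereocentre is controlled by the quaternary C5 of the oxolane: the C–C bond can form only on the ring face that carries the vinyl group (suprafacial on the allyl unit), so (5R) becomes (1S) while C5 becomes the sp2 carbon C4. The step needs the [2,3] path to win over the radical [1,2] shift and over cycloreversion to isoprene and an ynone enolate; low temperature, the stabilised anion and the enforced proximity of the termini should secure this. Methanol/K2CO3 then removes the silyl group in the same flask.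

Step 5
Reactants: 11 (1S)-1-ethynyl-4-methylcyclohex-3-en-1-ol
Product: 12 (1S,3S,4R)-3,4-epoxy-1-ethynyl-4-methylcyclohexan-1-ol (epoxide cis to the hydroxyl)
Conditions: VO(acac)2 (cat.), t-BuOOH, CH2Cl2, 0 °C to rt
Reagents that add atoms: tert-butyl hydroperoxide, CC(C)(C)OO
Why: Hydroxyl-directed epoxidation of a homoallylic cyclohexenol (peroxide delivered from the vanadium alkoxide) should place the oxygen on the face of the C1 hydroxyl, so C3 and C4 are set by C1; the alkyne is inert.

Step 6
Reactants: 12 (1S,3S,4R)-3,4-epoxy-1-ethynyl-4-methylcyclohexan-1-ol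
Product: 13 (1S,3S,4S)-4-chloro-1-ethynyl-4-methylcyclohexane-1,3-diol
Conditions: HCl (1 M in Et2O), CH2Cl2, −78 to −30 °C
Reagents that add atoms: hydrogen chloride, Cl
Why: Acid-mediated epoxide opening by chloride at the tertiary carbon (Markovnikov) coincides with the trans-diaxial Fürst–Plattner mode in the half-chair with the C1 hydroxyl axial, giving the tertiary chloride with inversion at C4 anti to the C3 hydroxyl; the C1 hydroxyl lies on the epoxide face and cannot intervene.

Step 7
Reactants: 13 (1S,3S,4S)-4-chloro-1-ethynyl-4-methylcyclohexane-1,3-diol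
Product: 16 (1S,3R,4R)-4-bromo-3-chloro-1-ethynyl-4-methylcyclohexan-1-ol, via secondary triflate 14 (not isolated), via chloronium triflate 15 (not isolated)
Conditions: Tf2O (1.05 equiv), 2,6-lutidine, CH2Cl2, −78 °C; then n-Bu4NBr (excess), −78 to −20 °C
Reagents that add atoms: tetrabutylammonium bromide, CCCC[N+](CCCC)(CCCC)CCCC.[Br-]
Why: Proposed new method: triflation of the secondary hydroxyl (the tertiary propargylic one is slower) gives an axial triflate trans-diaxial to the C4–Cl bond; direct SN2 at this neopentyl-type carbon is blocked, so ionisation should occur with anchimeric assistance by chlorine, which migrates from C4 to C3 on the upper face (inversion at C3), and bromide then opens the chloronium/β-chloro tertiary cation at the tertiary C4 from the lower face anti to chlorine (the ring-flipped half-chair with the small ethynyl group axial is accessible), giving the trans bromochloride with the tertiary bromide; the closest known reaction types are neighbouring-group participation by β-halogen in deoxyhalogenation and solvolysis and the diaxial–diequatorial 1,2-interchange of vicinal dihalides.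

Step 8
Reactants: 17 methacrolein; 18 vinylmagnesium bromide
Product: 19 2-methylpenta-1,4-dien-3-ol (racemic)
Conditions: THF, −78 to 0 °C; then H2O
Reagents that add atoms: vinylmagnesium bromide 18, C=C[Mg]Br
Why: 1,2-Addition of a vinyl Grignard reagent to an enal; no stereocontrol is needed because the carbinol carbon becomes a ketone in step 9.

Step 9
Reactants: 16 (1S,3R,4R)-4-bromo-3-chloro-1-ethynyl-4-methylcyclohexan-1-ol; 19 2-methylpenta-1,4-dien-3-ol
Product: 21 6-[(1S,3R,4R)-4-bromo-3-chloro-1-hydroxy-4-methylcyclohexyl]-2-methylhepta-1,6-dien-3-one, via enol tautomer 20 (not isolated)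
Conditions: [CpRu(MeCN)3]PF6 (10 mol %), 19 in excess, acetone, rt
Reagents that add atoms: 2-methylpenta-1,4-dien-3-ol 19, C=CC(O)C(C)=C
Why: Ruthenium-catalysed alkene–alkyne (Alder-ene type) coupling should form the C–C bond at the internal alkyne carbon (branched 1,1-disubstituted alkene, favoured by the quaternary propargylic carbinol), use the monosubstituted vinyl group of 19 rather than its isopropenyl group, and release by β-hydride elimination of the carbinol C–H an enol that tautomerises to the enone; no stereocentre is formed.

Step 10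
Reactants: 21 6-[(1S,3R,4R)-4-bromo-3-chloro-1-hydroxy-4-methylcyclohexyl]-2-methylhepta-1,6-dien-3-one
Product: 22 (1S,3R,4R)-4-bromo-3-chloro-1-[(5R)-5-hydroxy-6-methylhepta-1,6-dien-2-yl]-4-methylcyclohexan-1-ol
Conditions: (S)-1-methyl-3,3-diphenyltetrahydro-1H,3H-pyrrolo[1,2-c][1,3,2]oxazaborole [(S)-Me-CBS catalyst], catecholborane (excess), toluene, −78 °C; then MeOH, pH 7 buffer
Reagents that add atoms: none
Why: Corey–Bakshi–Shibata reduction, in which the oxazaborolidine binds the ketone with the isopropenyl group as the large and the CH2 chain as the small substituent, so the (S)-catalyst should deliver hydride to give the (5'R)-alcohol under catalyst control; catecholborane at −78 °C should leave the 1,1-disubstituted alkenes and the alkyl halides alone.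

**Compound list**

1 | (R)-(−)-linalool, (3R)-3,7-dimethylocta-1,6-dien-3-ol | C=C[C@](C)(O)CCC=C(C)C | starting material
2 | secondary ozonide (1,2,4-trioxolane) of the C6=C7 alkene of 1 | C=C[C@](C)(O)CCC1OOC(C)(C)O1 | intermediate
3 | (4R)-4-hydroxy-4-methylhex-5-enal | C=C[C@](C)(O)CCC=O | intermediate
4 | (5R)-5-ethenyl-5-methyloxolan-2-ol (anomer mixture) | C=C[C@@]1(C)CCC(O)O1 | intermediate
5 | (5R)-5-ethenyl-5-methyloxolan-2-yl acetate (anomer mixture) | C=C[C@@]1(C)CCC(OC(C)=O)O1 | intermediate
6 | tributyl[(trimethylsilyl)ethynyl]stannane | CCCC[Sn](CCCC)(CCCC)C#C[Si](C)(C)C | starting material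
7 | (5R)-5-ethenyl-5-methyl-4,5-dihydro-3H-furan-1-ium (oxocarbenium ion) | C=C[C@@]1(C)CCC=[O+]1 | intermediate
8 | (5R)-5-ethenyl-5-methyl-2-[(trimethylsilyl)ethynyl]oxolane (both C2 epimers) | C=C[C@@]1(C)CCC(C#C[Si](C)(C)C)O1 | intermediate
9 | C2-lithiated (5R)-5-ethenyl-5-methyl-2-[(trimethylsilyl)ethynyl]oxolane | C=C[C@@]1(C)CCC([Li])(C#C[Si](C)(C)C)O1 | intermediate
10 | (1S)-4-methyl-1-[(trimethylsilyl)ethynyl]cyclohex-3-en-1-ol (formed as its lithium alkoxide) | C[Si](C)(C)C#C[C@]1(O)CCC(C)=CC1 | intermediate
11 | (1S)-1-ethynyl-4-methylcyclohex-3-en-1-ol | C#C[C@]1(O)CCC(C)=CC1 | intermediate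
12 | (1S,3S,4R)-3,4-epoxy-1-ethynyl-4-methylcyclohexan-1-ol | C#C[C@]1(O)CC[C@@]2(C)O[C@H]2C1 | intermediate
13 | (1S,3S,4S)-4-chloro-1-ethynyl-4-methylcyclohexane-1,3-diol | C#C[C@]1(O)CC[C@](C)(Cl)[C@@H](O)C1 | intermediate
14 | C3 triflate of 13, (1S,3S,4S)-4-chloro-1-ethynyl-1-hydroxy-4-methylcyclohexan-3-yl trifluoromethanesulfonate | C#C[C@]1(O)CC[C@](C)(Cl)[C@@H](OS(=O)(=O)C(F)(F)F)C1 | intermediate
15 | chloronium triflate (chlorine bridging C3 and C4 on the face anti to the C1 hydroxyl) | C#C[C@]1(O)CC[C@]2(C)[Cl+][C@@H]2C1.[O-]S(=O)(=O)C(F)(F)F | intermediate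
16 | (1S,3R,4R)-4-bromo-3-chloro-1-ethynyl-4-methylcyclohexan-1-ol | C#C[C@]1(O)CC[C@@](C)(Br)[C@H](Cl)C1 | intermediate
17 | methacrolein | C=C(C)C=O | starting material
18 | vinylmagnesium bromide | C=C[Mg]Br | starting material
19 | 2-methylpenta-1,4-dien-3-ol (racemic) | C=CC(O)C(C)=C | intermediate
20 | 6-[(1S,3R,4R)-4-bromo-3-chloro-1-hydroxy-4-methylcyclohexyl]-2-methylhepta-1,3,6-trien-3-ol (enol) | C=C(C)C(O)=CCC(=C)[C@]1(O)CC[C@@](C)(Br)[C@H](Cl)C1 | intermediate
21 | 6-[(1S,3R,4R)-4-bromo-3-chloro-1-hydroxy-4-methylcyclohexyl]-2-methylhepta-1,6-dien-3-one | C=C(C)C(=O)CCC(=C)[C@]1(O)CC[C@@](C)(Br)[C@H](Cl)C1 | intermediate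
22 | (1S,3R,4R)-4-bromo-3-chloro-1-[(5R)-5-hydroxy-6-methylhepta-1,6-dien-2-yl]-4-methylcyclohexan-1-ol | C=C(C)[C@H](O)CCC(=C)[C@]1(O)CC[C@@](C)(Br)[C@H](Cl)C1 | target

**Step count**

Total step count: 10. Longest linear sequence: 9 steps (steps 1 to 7, 9 and 10; step 8 prepares the coupling partner).

**Steps most likely to fail**

Step 4 (proposed new method). The lithiated ether may not take the concerted path: it may fragment by cycloreversion, rearrange through the radical [1,2] pathway with loss of chirality transfer, or the base may attack silicon instead of deprotonating C2. The fallback uses known chemistry, sets out from stannane 6 and returns at 11. Tin–lithium exchange of 6 with MeLi gives lithium (trimethylsilyl)acetylide F1, which adds to commercial 4-methylcyclohex-3-en-1-one F2 to give racemic 4-methyl-1-[(trimethylsilyl)ethynyl]cyclohex-3-en-1-ol F3. K2CO3 in MeOH gives racemic 1-ethynyl-4-methylcyclohex-3-en-1-ol F4, and the (S)-enantiomer 11 is separated by preparative chromatography on a chiral stationary phase.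

Step 7 (proposed new method). The triflate may eliminate instead of ionising, the chloronium ion may be captured transannularly by the C1 hydroxyl to give a bridged ether, or bromide may enter without facial control. The fallback uses known chemistry, sets out from alkene 11 and returns at 16. Bromochlorination of 11 with N-bromosuccinimide and Et4NCl in CH2Cl2 at low temperature should follow the Markovnikov and trans-diaxial rules. From the bromonium ion syn to the hydroxyl it should give (1S,3S,4S)-3-bromo-4-chloro-1-ethynyl-4-methylcyclohexan-1-ol F5, together with its face isomer (1S,3R,4R)-3-bromo-4-chloro-1-ethynyl-4-methylcyclohexan-1-ol F6, which is removed by chromatography. Heating F5 in a polar aprotic solvent should then bring about the diaxial to diequatorial 1,2-interchange of vicinal halogens, in which each halogen keeps its face, and so convert F5 into 16; unchanged F5 is recycled. This fallback is expected to be less selective than the main sequence.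

Step 9. The cationic ruthenium catalyst may ionise the tertiary bromide (loss of HBr or transannular ether formation) or be deactivated by the halides before the coupling proceeds. The fallback reverses the order of events, sets out from alkyne 11 and returns at 21. Coupling of 11 with 19 under the same ruthenium catalysis gives, via the enol 6-[(1S)-1-hydroxy-4-methylcyclohex-3-en-1-yl]-2-methylhepta-1,3,6-trien-3-ol F7, the enone 6-[(1S)-1-hydroxy-4-methylcyclohex-3-en-1-yl]-2-methylhepta-1,6-dien-3-one F8. Epoxidation with mCPBA, which should select the electron-rich ring alkene and be guided cis by hydrogen bonding to the C1 hydroxyl, gives 6-[(1S,3S,4R)-3,4-epoxy-1-hydroxy-4-methylcyclohexyl]-2-methylhepta-1,6-dien-3-one F9. HCl opening as in step 6 gives 6-[(1S,3S,4S)-4-chloro-1,3-dihydroxy-4-methylcyclohexyl]-2-methylhepta-1,6-dien-3-one F10. Triflation and bromide treatment as in step 7 then lead, through the C3 triflate of that chlorodiol F11 and the corresponding chloronium triflate F12, to 21.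

Further compounds
F1 | step 4 | lithium (trimethylsilyl)acetylide | [Li]C#C[Si](C)(C)C
F2 | step 4 | 4-methylcyclohex-3-en-1-one | CC1=CCC(=O)CC1
F3 | step 4 | racemic 4-methyl-1-[(trimethylsilyl)ethynyl]cyclohex-3-en-1-ol | C[Si](C)(C)C#CC1(O)CCC(C)=CC1
F4 | step 4 | racemic 1-ethynyl-4-methylcyclohex-3-en-1-ol | C#CC1(O)CCC(C)=CC1
F5 | step 7 | (1S,3S,4S)-3-bromo-4-chloro-1-ethynyl-4-methylcyclohexan-1-ol | C#C[C@]1(O)CC[C@](C)(Cl)[C@@H](Br)C1
F6 | step 7 | (1S,3R,4R)-3-bromo-4-chloro-1-ethynyl-4-methylcyclohexan-1-ol | C#C[C@]1(O)CC[C@@](C)(Cl)[C@H](Br)C1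
F7 | step 9 | 6-[(1S)-1-hydroxy-4-methylcyclohex-3-en-1-yl]-2-methylhepta-1,3,6-trien-3-ol (enol) | C=C(C)C(O)=CCC(=C)[C@]1(O)CCC(C)=CC1
F8 | step 9 | 6-[(1S)-1-hydroxy-4-methylcyclohex-3-en-1-yl]-2-methylhepta-1,6-dien-3-one | C=C(C)C(=O)CCC(=C)[C@]1(O)CCC(C)=CC1
F9 | step 9 | 6-[(1S,3S,4R)-3,4-epoxy-1-hydroxy-4-methylcyclohexyl]-2-methylhepta-1,6-dien-3-one | C=C(C)C(=O)CCC(=C)[C@]1(O)CC[C@@]2(C)O[C@H]2C1
F10 | step 9 | 6-[(1S,3S,4S)-4-chloro-1,3-dihydroxy-4-methylcyclohexyl]-2-methylhepta-1,6-dien-3-one | C=C(C)C(=O)CCC(=C)[C@]1(O)CC[C@](C)(Cl)[C@@H](O)C1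
F11 | step 9 | C3 triflate of the chlorodiol F10 | C=C(C)C(=O)CCC(=C)[C@]1(O)CC[C@](C)(Cl)[C@@H](OS(=O)(=O)C(F)(F)F)C1
F12 | step 9 | chloronium triflate derived from F11 | C=C(C)C(=O)CCC(=C)[C@]1(O)CC[C@]2(C)[Cl+][C@@H]2C1.[O-]S(=O)(=O)C(F)(F)F
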